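**Retrosynthetic overview**
1. Ring C is the only ring built and it is closed last. Cutting O1–C2 gives an (E)-2',6'-dihydroxychalcone. In the forward sense this is an oxa-Michael closure plus iodine/DMSO dehydrogenation.
2. Cutting the chalcone Cα=Cβ bond gives the ring A methyl ketone (bought) and the ring B aldehyde, joined by a crossed aldol condensation without protecting groups.
3. Cutting the C2–OMe bond of the ring B aldehyde leads to syringaldehyde. In the forward sense this is a formal C–H methoxylation by phenol dearomatisation, methanol addition and rearomatisation (key C–O step, new).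
4. Rings A and B are bought as arenes, and the route is linear in three steps.

Assumption: the target SMILES holds no stereocentre and no stereogenic double bond, so the compound is achiral and no enantiocontrol is needed. Transient stereo-elements on the way are erased.

**Route**

Step 1
Reactants: 1 syringaldehyde (4-hydroxy-3,5-dimethoxybenzaldehyde)
Product: 4 4-hydroxy-2,3,5-trimethoxybenzaldehyde, via masked ortho-quinone monoketal 2 (not isolated), via methanol adduct 3 (not isolated)
Conditions: PhI(OAc)2 (1.00 equiv), dry MeOH (0.05 M), 0 °C, 20 min; then CH3SO3H (5–10 mol %), 45 °C, 3 h; acidic aqueous work-up (pH 2)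
Reagents that add atoms: methanol, CO
Why: Proposed new method: a formal C–H methoxylation meta to a phenol OH by dearomatisation, solvent addition and rearomatisation; the trivalent iodine reagent in MeOH turns 1 into ortho-quinone monoketal 2 (known phenol oxidation, with attack at the OMe-bearing ortho carbon because the formyl-bearing para carbon cannot carry the cation); in 2 the ring CH next to the ketal is both the β-carbon of the enal and the δ-carbon of the dienone, so acid-catalysed oxa-Michael addition of MeOH gives 3; ionisation of the oxygen-stabilised ketal of 3 and loss of the neighbouring proton expels MeOH and restores aromaticity irreversibly (2 and 4 are isomers); attack at the other free ring CH gives the same 4 because the ring of 1 is symmetric; over-oxidation of the more electron-rich 4 is avoided because the oxidant is spent at 0 °C before the acid is added; the closest known reaction types are Michael addition/rearomatisation of carbon nucleophiles (indoles, arenes, silyl enol ethers) on quinone monoketals and the acid-catalysed conversion of quinone bisketals into trimethoxybenzenes in MeOH; no stereocentre remains in 4.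

Step 2
Reactants: 4 4-hydroxy-2,3,5-trimethoxybenzaldehyde; 5 2',6'-dihydroxy-4'-methoxyacetophenone
Product: 6 (E)-1-(2,6-dihydroxy-4-methoxyphenyl)-3-(4-hydroxy-2,3,5-trimethoxyphenyl)prop-2-en-1-one
Conditions: BF3·OEt2 (50 mol %), 1,4-dioxane, rt, 6 h; H2O quench
Reagents that add atoms: none
Why: Lewis-acid Claisen–Schmidt (crossed aldol) condensation in which all three phenols stay un-ionised, so the aldehyde is not deactivated as a para-phenoxide as it would be in KOH, the hydrogen-bonded ketone enolises at its only enolisable site, the para-OH speeds dehydration to the thermodynamic E-alkene, and any ring-closed isomer 7 is carried along because step 3 passes through it.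

Step 3
Reactants: 6 (E)-1-(2,6-dihydroxy-4-methoxyphenyl)-3-(4-hydroxy-2,3,5-trimethoxyphenyl)prop-2-en-1-one
Product: 8 5-hydroxy-2-(4-hydroxy-2,3,5-trimethoxyphenyl)-7-methoxy-4H-chromen-4-one (5,4'-dihydroxy-7,2',3',5'-tetramethoxyflavone), via racemic flavanone 7 (not isolated)
Conditions: I2 (10 mol %), DMSO, 120 °C, 3 h; aq. Na2S2O3 work-up
Reagents that add atoms: none
Why: Iodine/DMSO oxidative cyclisation of a 2'-hydroxychalcone, in which 6-endo oxa-Michael addition of either of the two equivalent ortho-OH groups forms the O1–C2 bond, iodine dehydrogenates C2–C3 of 7 with DMSO as terminal oxidant, the other ortho-OH ends as the chelated 5-OH, the racemic C2 centre of 7 is erased, and free phenols are tolerated as in the iodine dehydrogenation of polyhydroxyflavanones.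

**Compound list**
1 | syringaldehyde (4-hydroxy-3,5-dimethoxybenzaldehyde) | COc1cc(C=O)cc(OC)c1O | starting material
2 | 3,3,5-trimethoxy-4-oxocyclohexa-1,5-diene-1-carbaldehyde (masked ortho-quinone monoketal) | O=CC1=CC(OC)(OC)C(=O)C(OC)=C1 | intermediate
3 | 4-hydroxy-3,5,5,6-tetramethoxycyclohexa-1,3-diene-1-carbaldehyde (racemic at C6, drawn as the push–pull dienol tautomer) | O=CC1=CC(OC)=C(O)C(OC)(OC)C1OC | intermediate
4 | 4-hydroxy-2,3,5-trimethoxybenzaldehyde | COc1cc(C=O)c(OC)c(OC)c1O | intermediate
5 | 2',6'-dihydroxy-4'-methoxyacetophenone, 1-(2,6-dihydroxy-4-methoxyphenyl)ethanone | CC(=O)c1c(O)cc(OC)cc1O | starting material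
6 | (E)-1-(2,6-dihydroxy-4-methoxyphenyl)-3-(4-hydroxy-2,3,5-trimethoxyphenyl)prop-2-en-1-one | COc1cc(O)c(C(=O)/C=C/c2cc(OC)c(O)c(OC)c2OC)c(O)c1 | intermediate
7 | 5-hydroxy-2-(4-hydroxy-2,3,5-trimethoxyphenyl)-7-methoxychroman-4-one (racemic at C2) | COc1cc(O)c2C(=O)CC(Oc2c1)c1cc(OC)c(O)c(OC)c1OC | intermediate
8 | 5-hydroxy-2-(4-hydroxy-2,3,5-trimethoxyphenyl)-7-methoxy-4H-chromen-4-one | COc1cc(O)c2c(=O)cc(-c3cc(OC)c(O)c(OC)c3OC)oc2c1 | target

**Totals**
Total step count: 3.
Longest linear sequence: 3 (1 → 4 → 6 → 8).

**Steps most likely to fail, highest risk first**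

Step 1 (the proposed new step).
- Risks: Diels–Alder dimerisation of 2. Attack at the formyl-bearing carbon followed by loss of the formyl group, which gives 2,6-dimethoxybenzoquinone-type products. Ketal hydrolysis by adventitious water. Reversible tying-up of the formyl group by the solvent, which the acidic aqueous work-up undoes. Methanol addition that is too slow to compete with these paths.
- Fallback (known chemistry): it sets out from 1 and comes back at 4. Electrophilic bromination of 1 (Br2, AcOH, rt; the two free ring positions are equivalent) gives 2-bromo-4-hydroxy-3,5-dimethoxybenzaldehyde F1. An Ullmann-type methoxylation catalysed by monovalent copper (NaOMe, CuBr 10 mol %, DMF/MeOH, 110 °C, then acidification) follows. It is modelled on the classic conversion of 5-bromovanillin into syringaldehyde, replaces Br by OMe and gives 4.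

Step 2.
- Risks: sluggish condensation of a very electron-rich aldehyde. Friedel–Crafts attack of the phloroglucinol-type ring A on the activated aldehyde. An untidy mixture of 6 and 7.
- Fallback: it sets out from 4 and 5 and comes back at 6, changing to a protected, base-mediated condensation.
  - Chloromethyl methyl ether with K2CO3 in acetone turns 4 into 2,3,5-trimethoxy-4-(methoxymethoxy)benzaldehyde F2.
  - The same reagents, with one equivalent, turn 5 into 1-[2-hydroxy-4-methoxy-6-(methoxymethoxy)phenyl]ethanone F3. The remaining OH is chelated and unreactive.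
  - Classical KOH/EtOH Claisen–Schmidt condensation at rt gives (E)-1-[2-hydroxy-4-methoxy-6-(methoxymethoxy)phenyl]-3-[2,3,5-trimethoxy-4-(methoxymethoxy)phenyl]prop-2-en-1-one F4.
  - HCl in MeOH at 50 °C removes both acetals to give 6. Any 7 formed alongside is equally fit for step 3.

Step 3.
- Risks: ring iodination at C6 or C8, or oxidative degradation of the free 2,6-dialkoxyphenol of ring B, in hot I2/DMSO.
- Fallback: it sets out from 6 and comes back at 8, separating the ring closure from the oxidation and switching to hydride abstraction. NaOAc in refluxing EtOH isomerises 6 to flavanone 7, which is isolated. 2,3-Dichloro-5,6-dicyano-1,4-benzoquinone (1.2 equiv, 1,4-dioxane, 90 °C) then takes hydride from C2, which is para-hydroxybenzylic and α to oxygen. Loss of the C3 proton gives 8. New compounds on this way: none F0.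

**Further compounds**
F1 | step 1 | 2-bromo-4-hydroxy-3,5-dimethoxybenzaldehyde | COc1cc(C=O)c(Br)c(OC)c1O
F2 | step 2 | 2,3,5-trimethoxy-4-(methoxymethoxy)benzaldehyde | COCOc1c(OC)cc(C=O)c(OC)c1OC
F3 | step 2 | 1-[2-hydroxy-4-methoxy-6-(methoxymethoxy)phenyl]ethanone | CC(=O)c1c(O)cc(OC)cc1OCOC
F4 | step 2 | (E)-1-[2-hydroxy-4-methoxy-6-(methoxymethoxy)phenyl]-3-[2,3,5-trimethoxy-4-(methoxymethoxy)phenyl]prop-2-en-1-one | COCOc1cc(OC)cc(O)c1C(=O)/C=C/c1cc(OC)c(OCOC)c(OC)c1OC
F0 | step 3 | none | none
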